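The route rests on disconnecting C2–C3 in the 14-membered lactone ring. The C1–C3 β-oxygenated ester, whose C3 carbinol is allylic to the (Z)-C4=C5 alkene, is an acetate-aldol retron. A SmI2 Reformatsky reaction of an O13 bromoacetate with a (Z)-enal forms the C2–C3 bond, creates the C3 stereocentre and closes the macrolactone in one non-basic operation. The precursor is the 2,5-trans tetrahydrofuran ring (O, C11–C14) from 2-deoxy-D-glucose. It bears the C13 bromoacetate, the silyl-protected C15–C19 ester side chain and the C10–C3 chain with the (Z)-chloroalkene and the (Z)-enal, assembled by a B-alkyl Suzuki coupling at C8–C9.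

Key step: step 19

Remark: atoms are numbered as in the target (C1 lactone carbonyl, C19 carboxyl carbon; tetrahydrofuran ring = O, C11, C12, C13, C14). C11–C16 of the target are C1–C6 of 2-deoxy-D-glucose, whose C3, C4 and C5 configurations are those of C13, C14 and C15, so only C11 and C3 have to be created. The target is taken as the (3R,11R,13R,14R,15R,4Z,7Z,16E) isomer that its SMILES defines. TBS = tert-butyldimethylsilyl.

Step 1
Reactants: 1 2-deoxy-D-glucose
Product: 2 2-deoxy-D-arabino-hexono-1,4-lactone
Conditions: Br2, BaCO3, H2O, rt; filter; acidic ion-exchange resin; concentrate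
Reagents that add atoms: none
Why: Bromine-water oxidation of the aldose hemiacetal gives 2-deoxygluconic acid, which closes on concentration to the stable five-membered 1,4-lactone, so that O4 (the later ring oxygen) is tied to C1 (the later C11) without touching C3, C4 or C5.

Step 2
Reactants: 2 2-deoxy-D-arabino-hexono-1,4-lactone
Product: 3 2-deoxy-5,6-O-isopropylidene-D-arabino-hexono-1,4-lactone
Conditions: Me2C(OMe)2, TsOH·H2O (cat.), acetone, rt
Reagents that add atoms: 2,2-dimethoxypropane, COC(C)(C)OC
Why: Acid-catalysed transacetalisation forms the five-membered dioxolane on the terminal 5,6-diol in preference to a six-membered 3,5-acetal, which leaves only the C3 hydroxyl (the later O13) free.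

Step 3
Reactants: 3 2-deoxy-5,6-O-isopropylidene-D-arabino-hexono-1,4-lactone
Product: 4 2-deoxy-5,6-O-isopropylidene-3-O-(2-naphthylmethyl)-D-arabino-hexono-1,4-lactone
Conditions: 2-(bromomethyl)naphthalene, Ag2O, n-Bu4NI (cat.), CH2Cl2, rt, dark
Reagents that add atoms: 2-(bromomethyl)naphthalene, BrCc1ccc2ccccc2c1
Why: Ag2O-promoted Williamson-type etherification needs no strong base and so avoids β-elimination of the β-hydroxy lactone; the 2-naphthylmethyl ether is chosen because it should survive the acids ahead and can later be removed oxidatively beside a TBS ether.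

Step 4
Reactants: 4 2-deoxy-5,6-O-isopropylidene-3-O-(2-naphthylmethyl)-D-arabino-hexono-1,4-lactone
Product: 5 1-C-ethynyl hemiketal of lactone 4 (both anomers)
Conditions: HC≡CMgBr, THF, −78 to −30 °C; then aq NH4Cl
Reagents that add atoms: ethynylmagnesium bromide, C#C[Mg]Br
Why: Addition of an acetylide Grignard reagent to a γ-lactone stops at the tetrahedral magnesium alkoxide at low temperature, so a single ethynyl group is introduced and the hemiketal is obtained on work-up.

Step 5
Reactants: 5 1-C-ethynyl hemiketal of lactone 4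
Product: 6 C11-ethynyl tetrahydrofuran (11S,13R,14S,15R) with the C13 naphthylmethyl ether and the C15/C16 acetonide
Conditions: Et3SiH, BF3·OEt2, CH2Cl2/MeCN, −78 to −40 °C
Reagents that add atoms: none
Why: In this ionic reduction of a hemiketal BF3 ionises 5 to the five-membered oxocarbenium ion and Et3SiH delivers hydride along the inside-attack trajectory of the envelope in which the C13 alkoxy group is pseudoaxial and the cis C14 substituent pseudoequatorial, that is cis to O13, which places the ethynyl group trans to both and sets C11.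

Step 6
Reactants: 6 C11-ethynyl tetrahydrofuran
Product: 7 C11-vinyl tetrahydrofuran (11S,13R,14S,15R) with the C13 naphthylmethyl ether and the C15/C16 acetonide
Conditions: H2 (1 atm), Pd/CaCO3 poisoned with Pb(OAc)2, quinoline, EtOAc, rt
Reagents that add atoms: none
Why: Semihydrogenation of the terminal alkyne over lead-poisoned palladium with quinoline should stop at the alkene and leave the naphthylmethyl ether and the acetal untouched.

Step 7
Reactants: 7 C11-vinyl tetrahydrofuran acetonide
Product: 8 C11-vinyl tetrahydrofuran C15,C16-diol (11S,13R,14R,15R)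
Conditions: AcOH/H2O (4:1), 40 °C
Reagents that add atoms: none
Why: Mild aqueous-acid hydrolysis cleaves the isopropylidene acetal while the naphthylmethyl ether and the vinyl tetrahydrofuran are stable.

Step 8
Reactants: 8 C11-vinyl tetrahydrofuran C15,C16-diol
Product: 9 C15,C16-bis-TBS ether (11S,13R,14S,15R)
Conditions: TBSOTf, 2,6-lutidine, CH2Cl2, −78 to 0 °C
Reagents that add atoms: tert-butyldimethylsilyl trifluoromethanesulfonate, CC(C)(C)[Si](C)(C)OS(=O)(=O)C(F)(F)F
Why: The silyl triflate with a hindered pyridine base silylates both the primary and the hindered secondary hydroxyl completely.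

Step 9
Reactants: 9 C15,C16-bis-TBS ether
Product: 10 C16 primary alcohol with the C15 TBS ether (11S,13R,14S,15R)
Conditions: HF·pyridine, pyridine, THF, 0 °C
Reagents that add atoms: none
Why: Buffered HF·pyridine cleaves the accessible primary TBS ether much faster than the secondary one at C15, the usual selective monodesilylation of a bis-silyl ether.

Step 10
Reactants: 10 C16 primary alcohol with the C15 TBS ether
Product: 12 ethyl (E)-2-methyl-enoate at C16=C17 (11S,13R,14S,15R; ester carbon = later C19), via C16 aldehyde 11 (not isolated)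
Conditions: Dess–Martin periodinane, CH2Cl2, 0 °C to rt; then Ph3P=C(CH3)CO2Et (excess), rt
Reagents that add atoms: ethyl 2-(triphenylphosphoranylidene)propanoate, CCOC(=O)C(C)=P(c1ccccc1)(c1ccccc1)c1ccccc1
Why: Dess–Martin oxidation gives the configurationally labile α-silyloxy aldehyde, which is trapped in the same flask by the stabilised α-methyl ylide in a Wittig reaction that should give the (E)-trisubstituted enoate and avoids epimerisation at C15.

Step 11
Reactants: 12 ethyl (E)-2-methyl-enoate
Product: 13 (E)-2-methyl-enoic acid (11S,13R,14S,15R)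
Conditions: LiOH, THF/MeOH/H2O, rt; then aq HCl to pH 4, 0 °C
Reagents that add atoms: lithium hydroxide, [Li+].[OH-]
Why: Saponification of the ethyl ester with LiOH leaves the silyl and naphthylmethyl ethers and the alkene geometry intact.

Step 12
Reactants: 13 (E)-2-methyl-enoic acid
Product: 15 (E)-alkenyl diazomethyl ketone (11S,13R,14S,15R), via isobutyl carbonic mixed anhydride 14 (not isolated)
Conditions: i-BuOCOCl, N-methylmorpholine, THF, −20 °C; then CH2N2, Et2O, 0 °C to rt
Reagents that add atoms: diazomethane, C=[N+]=[N-]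
Why: In this first half of the Arndt–Eistert homologation diazomethane is acylated by the mixed anhydride at the more electrophilic acyl carbonyl, which should give the diazoketone without touching the unactivated vinyl group or the alkene geometry.

Step 13
Reactants: 15 (E)-alkenyl diazomethyl ketone
Product: 17 2-(trimethylsilyl)ethyl (16E)-β,γ-unsaturated ester with the C13 naphthylmethyl ether (11S,13R,14S,15R), via vinylketene 16 (not isolated)
Conditions: PhCO2Ag (cat.), Et3N, Me3SiCH2CH2OH, THF, rt, dark
Reagents that add atoms: 2-(trimethylsilyl)ethanol, C[Si](C)(C)CCO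
Why: In the silver-catalysed Wolff rearrangement the alkenyl group migrates with retention of its geometry to give vinylketene 16, and 2-(trimethylsilyl)ethanol adds to the ketene in a 1,2-sense so that the ester forms with the (E)-C16=C17 alkene out of conjugation.

Step 14
Reactants: 17 2-(trimethylsilyl)ethyl ester with the C13 naphthylmethyl ether
Product: 18 C11-vinyl tetrahydrofuran C13 alcohol with the complete side chain (11S,13R,14S,15R,16E)
Conditions: DDQ, CH2Cl2/pH 7 buffer, 0 °C to rt
Reagents that add atoms: none
Why: DDQ oxidises the electron-rich naphthylmethyl ether by benzylic hydride abstraction and the oxocarbenium ion is hydrolysed, a standard oxidative ether cleavage that should spare the TBS ether, the ester and the unactivated alkenes.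

Step 15
Reactants: 19 propargyl alcohol; 20 1,1,3-trichloroprop-1-ene
Product: 22 (2Z)-6,6-dichloro-2-methylhexa-2,5-dien-1-ol (C3–C8 of the target), via alkenylmagnesium chelate 21 (not isolated)
Conditions: MeMgBr, CuI (cat.), THF, −10 °C to rt; then 20, −20 °C to rt; aq NH4Cl
Reagents that add atoms: methylmagnesium bromide, C[Mg]Br
Why: Copper-catalysed anti-carbomagnesiation of the propargylic magnesium alkoxide puts methyl on C4 and magnesium on C5 cis to the CH2O group in the five-membered chelate 21, and copper-catalysed SN2 allylation at the CH2Cl carbon of 20 replaces magnesium with retention, which fixes the (Z)-trisubstituted C4=C5 alkene.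

Step 16
Reactants: 18 C11-vinyl tetrahydrofuran C13 alcohol; 22 (2Z)-6,6-dichloro-2-methylhexa-2,5-dien-1-ol
Product: 24 C3,C13-diol with the C3–C19 skeleton (11R,13R,14S,15R,4Z,7Z,16E), via B-alkyl-9-BBN 23 (not isolated)
Conditions: 9-BBN dimer (excess), THF, 0 °C to rt; then degassed aq K3PO4, 22, Pd2(dba)3 (cat.), XantPhos (cat.), THF, 65 °C
Reagents that add atoms: none
Why: Anti-Markovnikov hydroboration of the monosubstituted alkene by 9-BBN (the trisubstituted alkene and the ester are left) gives borane 23, and in the B-alkyl Suzuki–Miyaura coupling zerovalent palladium inserts into the less hindered C–Cl bond trans to the C6 substituent of 22 while the wide-bite-angle XantPhos favours a single coupling, which leaves chlorine cis to C6 and gives the (7Z)-chloroalkene.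

Step 17
Reactants: 24 C3,C13-diol
Product: 25 (4Z)-enal with the free C13 hydroxyl (11R,13R,14S,15R,4Z,7Z,16E)
Conditions: TEMPO (cat.), PhI(OAc)2, CH2Cl2, rt
Reagents that add atoms: none
Why: The oxoammonium oxidation with TEMPO and PhI(OAc)2 is selective for the primary allylic alcohol over the hindered secondary C13 hydroxyl and, being neutral, should keep the (Z)-geometry of the enal.

Step 18
Reactants: 25 (4Z)-enal with the free C13 hydroxyl; 26 bromoacetyl bromide
Product: 27 O13 bromoacetate of the (4Z)-enal (11R,13R,14S,15R,4Z,7Z,16E)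
Conditions: pyridine, CH2Cl2, −40 to 0 °C
Reagents that add atoms: none
Why: Acylation of the secondary C13 hydroxyl by the acid bromide needs no nucleophilic catalyst and pyridine at low temperature only takes up HBr, so the (Z)-enal should survive.

Step 19
Reactants: 27 O13 bromoacetate of the (4Z)-enal
Product: 29 (3R)-C3-hydroxy macrolide with the C15 TBS ether and the 2-(trimethylsilyl)ethyl ester (3R,11R,13R,14S,15R,4Z,7Z,16E), via samarium enolate 28 (not isolated)
Conditions: SmI2 (about 4 equiv, 0.1 M in THF), THF, −78 °C, slow addition of 27 (high dilution); then aq NH4Cl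
Reagents that add atoms: none
Why: Two single-electron transfers from SmI2 cleave the C–Br bond of 27 and give the trivalent samarium ester enolate 28, whose oxophilic metal binds the C3 aldehyde oxygen so that C2 adds to the carbonyl through a cyclic chelate, and protonation of the samarium aldolate on work-up gives 29. The closest known reaction type is the SmI2-mediated intramolecular Reformatsky reaction used to close medium and large lactones. The 14-membered ring is closed by C2–C3 bond formation in a 14-exo-trig aldol addition (enolate C1=C2 inside the new ring), kept intramolecular by slow addition of 27 to excess SmI2 at high dilution. The new C3 stereocentre is set by the facial preference of this macrocyclic chelated transition state, which the rigid tetrahydrofuran ring with its C11 and C13 stereocentres and the two (Z)-alkenes restrict but do not make predictable; the (3R)-alcohol is needed, and because the (3S)-epimer can be acetylated with inversion, both faces lead on to 30. Chemoselectivity is needed for C–Br reduction over ketyl formation at the enal and for 1,2- over 1,4-addition; the α-bromo ester is reduced far faster than an aldehyde at −78 °C, and the α-methyl group together with the hard oxophilic enolate disfavours conjugate addition. The medium contains no Brønsted base, which protects the geometry of the C4=C5 enal and keeps the skipped C4–C8 diene and the deconjugated side-chain ester in place.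

Step 20
Reactants: 29 (3R)-C3-hydroxy macrolide
Product: 30 C3 acetate of the macrolide (3R,11R,13R,14S,15R,4Z,7Z,16E)
Conditions: Ac2O, pyridine, DMAP (cat.), CH2Cl2, 0 °C
Reagents that add atoms: acetic anhydride, CC(=O)OC(C)=O
Why: DMAP-catalysed acetylation of the secondary allylic C3 alcohol proceeds with retention and under conditions too mild for β-elimination of the resulting β-acetoxy lactone.

Step 21
Reactants: 30 C3 acetate of the macrolide
Product: 31 target acid (3R,11R,13R,14R,15R,4Z,7Z,16E)
Conditions: n-Bu4NF, AcOH, THF, 0 °C to rt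
Reagents that add atoms: none
Why: Fluoride cleaves the C15 silyl ether and fragments the 2-(trimethylsilyl)ethyl ester (to the carboxylate, ethylene and Me3SiF) in one operation, and the acetic acid buffer should suppress E1cB loss of the C3 acetate and acyl migration to the freed C15 hydroxyl.

Compound list

1 | 2-deoxy-D-glucose | O=CC[C@@H](O)[C@H](O)[C@H](O)CO | starting material
2 | 2-deoxy-D-arabino-hexono-1,4-lactone | O=C1C[C@@H](O)[C@H](O1)[C@H](O)CO | intermediate
3 | 2-deoxy-5,6-O-isopropylidene-D-arabino-hexono-1,4-lactone | O=C1C[C@@H](O)[C@H](O1)[C@H]1COC(C)(C)O1 | intermediate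
4 | 2-deoxy-5,6-O-isopropylidene-3-O-(2-naphthylmethyl)-D-arabino-hexono-1,4-lactone | O=C1C[C@@H](OCc2ccc3ccccc3c2)[C@H](O1)[C@H]1COC(C)(C)O1 | intermediate
5 | 1-C-ethynyl hemiketal of 4 (mixture of anomers at the later C11) | C#CC1(O)C[C@@H](OCc2ccc3ccccc3c2)[C@H](O1)[C@H]1COC(C)(C)O1 | intermediate
6 | C11-ethynyl tetrahydrofuran, ethynyl trans to O13 and to the C14 substituent, C13 naphthylmethyl ether, C15/C16 acetonide (11S,13R,14S,15R) | C#C[C@@H]1C[C@@H](OCc2ccc3ccccc3c2)[C@H](O1)[C@H]1COC(C)(C)O1 | intermediate
7 | C11-vinyl tetrahydrofuran, C13 naphthylmethyl ether, C15/C16 acetonide (11S,13R,14S,15R) | C=C[C@@H]1C[C@@H](OCc2ccc3ccccc3c2)[C@H](O1)[C@H]1COC(C)(C)O1 | intermediate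
8 | C11-vinyl tetrahydrofuran C15,C16-diol, C13 naphthylmethyl ether (11S,13R,14R,15R) | C=C[C@@H]1C[C@@H](OCc2ccc3ccccc3c2)[C@H](O1)[C@H](O)CO | intermediate
9 | C15,C16-bis-TBS ether (11S,13R,14S,15R) | C=C[C@@H]1C[C@@H](OCc2ccc3ccccc3c2)[C@H](O1)[C@H](O[Si](C)(C)C(C)(C)C)CO[Si](C)(C)C(C)(C)C | intermediate
10 | C16 primary alcohol, C15 TBS ether (11S,13R,14S,15R) | C=C[C@@H]1C[C@@H](OCc2ccc3ccccc3c2)[C@H](O1)[C@H](O[Si](C)(C)C(C)(C)C)CO | intermediate
11 | C16 aldehyde, C15 TBS ether (11S,13R,14S,15S), not isolated | C=C[C@@H]1C[C@@H](OCc2ccc3ccccc3c2)[C@H](O1)[C@H](O[Si](C)(C)C(C)(C)C)C=O | intermediate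
12 | ethyl (E)-2-methyl-enoate at C16=C17 (11S,13R,14S,15R) | C=C[C@@H]1C[C@@H](OCc2ccc3ccccc3c2)[C@H](O1)[C@H](O[Si](C)(C)C(C)(C)C)/C=C(\C)C(=O)OCC | intermediate
13 | (E)-2-methyl-enoic acid (11S,13R,14S,15R) | C=C[C@@H]1C[C@@H](OCc2ccc3ccccc3c2)[C@H](O1)[C@H](O[Si](C)(C)C(C)(C)C)/C=C(\C)C(=O)O | intermediate
14 | isobutyl carbonic mixed anhydride of 13, not isolated | C=C[C@@H]1C[C@@H](OCc2ccc3ccccc3c2)[C@H](O1)[C@H](O[Si](C)(C)C(C)(C)C)/C=C(\C)C(=O)OC(=O)OCC(C)C | intermediate
15 | (E)-alkenyl diazomethyl ketone (11S,13R,14S,15R) | C=C[C@@H]1C[C@@H](OCc2ccc3ccccc3c2)[C@H](O1)[C@H](O[Si](C)(C)C(C)(C)C)/C=C(\C)C(=O)C=[N+]=[N-] | intermediate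
16 | (E)-vinylketene, not isolated | C=C[C@@H]1C[C@@H](OCc2ccc3ccccc3c2)[C@H](O1)[C@H](O[Si](C)(C)C(C)(C)C)/C=C(\C)C=C=O | intermediate
17 | 2-(trimethylsilyl)ethyl (16E)-β,γ-unsaturated ester, C13 naphthylmethyl ether, C15 TBS ether (11S,13R,14S,15R) | C=C[C@@H]1C[C@@H](OCc2ccc3ccccc3c2)[C@H](O1)[C@H](O[Si](C)(C)C(C)(C)C)/C=C(\C)CC(=O)OCC[Si](C)(C)C | intermediate
18 | C11-vinyl tetrahydrofuran C13 alcohol with the C15 TBS ether and the 2-(trimethylsilyl)ethyl ester side chain (11S,13R,14S,15R,16E) | C=C[C@@H]1C[C@@H](O)[C@H](O1)[C@H](O[Si](C)(C)C(C)(C)C)/C=C(\C)CC(=O)OCC[Si](C)(C)C | intermediate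
19 | propargyl alcohol | OCC#C | starting material
20 | 1,1,3-trichloroprop-1-ene | ClCC=C(Cl)Cl | starting material
21 | alkenylmagnesium chelate (4-methyl-2,5-dihydro-1,2-oxamagnesole), not isolated | CC1=C[Mg]OC1 | intermediate
22 | (2Z)-6,6-dichloro-2-methylhexa-2,5-dien-1-ol | OC/C(C)=C\CC=C(Cl)Cl | intermediate
23 | B-alkyl-9-BBN at C9 with the C13 oxygen as its 9-BBN borinate, not isolated | C(C[C@@H]1C[C@@H](OB2C3CCCC2CCC3)[C@H](O1)[C@H](O[Si](C)(C)C(C)(C)C)/C=C(\C)CC(=O)OCC[Si](C)(C)C)B1C2CCCC1CCC2 | intermediate
24 | C3,C13-diol with the (7Z)-chloroalkene (11R,13R,14S,15R,4Z,7Z,16E) | O[C@@H]1C[C@@H](CC/C(Cl)=C/C/C=C(/C)CO)O[C@@H]1[C@H](O[Si](C)(C)C(C)(C)C)/C=C(\C)CC(=O)OCC[Si](C)(C)C | intermediate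
25 | (4Z)-enal with the free C13 hydroxyl (11R,13R,14S,15R,4Z,7Z,16E) | O[C@@H]1C[C@@H](CC/C(Cl)=C/C/C=C(/C)C=O)O[C@@H]1[C@H](O[Si](C)(C)C(C)(C)C)/C=C(\C)CC(=O)OCC[Si](C)(C)C | intermediate
26 | bromoacetyl bromide | BrCC(Br)=O | starting material
27 | O13 bromoacetate of the (4Z)-enal, cyclisation precursor (11R,13R,14S,15R,4Z,7Z,16E) | BrCC(=O)O[C@@H]1C[C@@H](CC/C(Cl)=C/C/C=C(/C)C=O)O[C@@H]1[C@H](O[Si](C)(C)C(C)(C)C)/C=C(\C)CC(=O)OCC[Si](C)(C)C | intermediate
28 | samarium enolate of the O13 acetate (trivalent samarium, two iodides), not isolated | C=C(O[Sm](I)I)O[C@@H]1C[C@@H](CC/C(Cl)=C/C/C=C(/C)C=O)O[C@@H]1[C@H](O[Si](C)(C)C(C)(C)C)/C=C(\C)CC(=O)OCC[Si](C)(C)C | intermediate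
29 | (3R)-C3-hydroxy macrolide, C15 TBS ether, 2-(trimethylsilyl)ethyl ester (3R,11R,13R,14S,15R,4Z,7Z,16E) | O[C@@H]1CC(=O)O[C@@H]2C[C@@H](CC/C(Cl)=C/C/C=C\1C)O[C@@H]2[C@H](O[Si](C)(C)C(C)(C)C)/C=C(\C)CC(=O)OCC[Si](C)(C)C | intermediate
30 | C3 acetate of the protected macrolide (3R,11R,13R,14S,15R,4Z,7Z,16E) | CC(=O)O[C@@H]1CC(=O)O[C@@H]2C[C@@H](CC/C(Cl)=C/C/C=C\1C)O[C@@H]2[C@H](O[Si](C)(C)C(C)(C)C)/C=C(\C)CC(=O)OCC[Si](C)(C)C | intermediate
31 | target acid (3R,11R,13R,14R,15R,4Z,7Z,16E) | CC(=O)O[C@@H]1CC(=O)O[C@@H]2C[C@@H](CC/C(Cl)=C/C/C=C\1C)O[C@@H]2[C@H](O)/C=C(\C)CC(=O)O | target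

Total step count: 21 steps.
Longest linear sequence: 20 steps (steps 1–14 and 16–21, from 2-deoxy-D-glucose); step 15 makes the second fragment.

Steps most likely to fail

Step 19. The samarium-chelated macrocyclic aldol may attack the aldehyde mainly from the wrong face, so that the C3 carbinol forms with the opposite configuration. The fallback sets out from 27 and no longer relies on the aldol face selectivity for C3. The same ring closure is run and the (3S)-epimeric hydroxy macrolide F1 is isolated. It is treated with PPh3, diisopropyl azodicarboxylate and acetic acid in toluene at 0 °C (Mitsunobu reaction), which displaces the activated allylic oxygen by acetate with inversion. This returns to the route at 30 and bypasses step 20.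

Step 16. Oxidative addition into the C–Cl bond may be slow, so that the alkylborane is lost by protodeboronation or β-hydride elimination, a second coupling may take place at the remaining chloride, or the aqueous phosphate may move the C16=C17 alkene into conjugation with the ester. The fallback replaces boron by zinc and works without base. It sets out from 18:
- Hydroboration with 9-BBN and oxidation with NaBO3·4H2O should give the C9 primary alcohol F2.
- I2, PPh3 and imidazole should convert only the primary hydroxyl into the C9 iodide F3.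
- Et3SiCl and imidazole should give its C13 triethylsilyl ether F4.
- Zinc dust with LiCl in THF should insert to give the alkylzinc iodide F5, which is not isolated.
- Diene 22 is silylated (Et3SiCl, imidazole) to its triethylsilyl ether F6.
- Negishi coupling of F5 with F6 under PdCl2(DPEphos) catalysis in THF/DMF at rt should again replace only the chlorine trans to C6 and give the bis(triethylsilyl) ether F7.
- Pyridinium p-toluenesulfonate in MeOH at 0 °C should remove both triethylsilyl groups beside the TBS ether and return to the route at 24.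

Step 13. The alkenyl diazoketone may be diverted by carbenoid side reactions, or the amine may move the new β,γ-alkene into conjugation. The fallback builds C18–C19 by carbonylation and sets out from 12:
- DIBAL-H in CH2Cl2 at −78 °C should give the (E)-allylic alcohol F8.
- 4-Nitrophenyl 2-(trimethylsilyl)ethyl carbonate with DMAP should give the allyl 2-(trimethylsilyl)ethyl carbonate F9.
- Pd(OAc)2/PPh3 under CO in THF at 50 °C should effect decarboxylative alkoxycarbonylation: ionisation to the π-allylpalladium, CO insertion at the less hindered CH2 terminus and capture by the released silylethoxide. This returns to the route at 17.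

Further compounds

F1 | step 19 | (3S)-epimer of hydroxy macrolide 29 | O[C@H]1CC(=O)O[C@@H]2C[C@@H](CC/C(Cl)=C/C/C=C\1C)O[C@@H]2[C@H](O[Si](C)(C)C(C)(C)C)/C=C(\C)CC(=O)OCC[Si](C)(C)C
F2 | step 16 | C9 primary alcohol from 18 (C9,C13-diol) | OCC[C@@H]1C[C@@H](O)[C@H](O1)[C@H](O[Si](C)(C)C(C)(C)C)/C=C(\C)CC(=O)OCC[Si](C)(C)C
F3 | step 16 | C9 iodide with the free C13 hydroxyl | ICC[C@@H]1C[C@@H](O)[C@H](O1)[C@H](O[Si](C)(C)C(C)(C)C)/C=C(\C)CC(=O)OCC[Si](C)(C)C
F4 | step 16 | C9 iodide, C13 triethylsilyl ether | ICC[C@@H]1C[C@@H](O[Si](CC)(CC)CC)[C@H](O1)[C@H](O[Si](C)(C)C(C)(C)C)/C=C(\C)CC(=O)OCC[Si](C)(C)C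
F5 | step 16 | C9 alkylzinc iodide, C13 triethylsilyl ether (not isolated) | I[Zn]CC[C@@H]1C[C@@H](O[Si](CC)(CC)CC)[C@H](O1)[C@H](O[Si](C)(C)C(C)(C)C)/C=C(\C)CC(=O)OCC[Si](C)(C)C
F6 | step 16 | triethylsilyl ether of diene 22 | CC[Si](CC)(CC)OC/C(C)=C\CC=C(Cl)Cl
F7 | step 16 | coupled C3,C13-bis(triethylsilyl) ether | CC[Si](CC)(CC)O[C@@H]1C[C@@H](CC/C(Cl)=C/C/C=C(/C)CO[Si](CC)(CC)CC)O[C@@H]1[C@H](O[Si](C)(C)C(C)(C)C)/C=C(\C)CC(=O)OCC[Si](C)(C)C
F8 | step 13 | (E)-allylic alcohol from enoate 12 | C=C[C@@H]1C[C@@H](OCc2ccc3ccccc3c2)[C@H](O1)[C@H](O[Si](C)(C)C(C)(C)C)/C=C(\C)CO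
F9 | step 13 | allyl 2-(trimethylsilyl)ethyl carbonate of F8 | C=C[C@@H]1C[C@@H](OCc2ccc3ccccc3c2)[C@H](O1)[C@H](O[Si](C)(C)C(C)(C)C)/C=C(\C)COC(=O)OCC[Si](C)(C)C
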